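Ring B of the aryltetralin is cut at C4–C4a and C1–C8a, leaving ring A as an aryne and C1–C4, with C10 on C3, as a cyclobutanone. The feature exploited lies in ring A: C4a and C8a are adjacent and C8, beside C8a, carries OMe, so aryne C4a≡C8a is polarised to accept C4 at C4a and C1 at C8a. In one operation o-silylaryl triflate 10 and the desymmetrised cyclobutanone enol silane 13 should give 1-tetralone 17, ring B closed and C3 already set. Both syringyl rings derive from boronic acid 5. The C1 ketone then brings in C9 and the aryl group, and only C9–OH is free for sulfation.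

Key step: step 7

Numbering: tetralin numbering throughout (C1 bears the aryl group, C2 bears C9, C3 bears C10, C4 is CH2; ring A is C4a, C5–C8, C8a). The target is (1R,2S,3S), all-trans.
Assumption: the lithium amide of (S,S)-bis(1-phenylethyl)amine is taken to give (R)-13, by analogy with other 3-substituted cyclobutanones. If the sense is opposite, the (R,R)-amine is used and nothing else changes.
Assumption: the target is the free hydrogen sulfate as drawn, so the last step ends with exchange of sodium for a proton.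

Step 1
Reactants: 1 4-bromo-2,6-dimethoxyphenol
Product: 2 2-(benzyloxy)-5-bromo-1,3-dimethoxybenzene
Conditions: BnBr, K2CO3, DMF, 60 °C
Reagents that add atoms: benzyl bromide, BrCc1ccccc1
Why: Williamson ether synthesis (SN2 of the phenoxide on the benzylic bromide); benzyl is chosen because all O-benzyl groups can leave together by hydrogenolysis at the end without touching the sulfate.

Step 2
Reactants: 2 2-(benzyloxy)-5-bromo-1,3-dimethoxybenzene
Product: 5 [4-(benzyloxy)-3,5-dimethoxyphenyl]boronic acid, via aryllithium 3 (not isolated), via lithium borate 4 (not isolated)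
Conditions: n-BuLi, THF, −78 °C; B(Oi-Pr)3, −78 °C to rt; 1 M HCl
Reagents that add atoms: triisopropyl borate, CC(C)OB(OC(C)C)OC(C)C; water, O
Why: Bromine–lithium exchange, borylation and hydrolysis; at −78 °C the exchange is much faster than deprotonation of the benzylic ether CH2.

Step 3
Reactants: 5 [4-(benzyloxy)-3,5-dimethoxyphenyl]boronic acid (part of the batch; the rest goes to step 10)
Product: 6 4-(benzyloxy)-3,5-dimethoxyphenol
Conditions: 30% aq H2O2, THF, 0 °C to rt; aq Na2SO3
Reagents that add atoms: hydrogen peroxide, OO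
Why: ipso-Hydroxylation of an arylboronic acid (1,2-shift of the aryl group from boron to oxygen in the hydroperoxide adduct) places the oxygen on the future C4a.

Step 4
Reactants: 6 4-(benzyloxy)-3,5-dimethoxyphenol
Product: 7 4-(benzyloxy)-2-bromo-3,5-dimethoxyphenol
Conditions: NBS (1.0 equiv), CH2Cl2, −78 to 0 °C
Reagents that add atoms: N-bromosuccinimide, O=C1CCC(=O)N1Br
Why: Electrophilic aromatic bromination ortho to the free phenol; 6 has a mirror plane, so its two open positions are equivalent and only one monobromide can form, while one equivalent of NBS at low temperature limits dibromination and oxidation.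

Step 5
Reactants: 7 4-(benzyloxy)-2-bromo-3,5-dimethoxyphenol
Product: 10 4-(benzyloxy)-3,5-dimethoxy-2-(trimethylsilyl)phenyl trifluoromethanesulfonate, via silyl ether 8 (not isolated), via lithium phenoxide 9 (not isolated)
Conditions: (Me3Si)2NH, THF, 65 °C, evaporate; n-BuLi, THF, −78 °C; Tf2O, −78 to 0 °C
Reagents that add atoms: hexamethyldisilazane, C[Si](C)(C)N[Si](C)(C)C; trifluoromethanesulfonic anhydride, O=S(=O)(OS(=O)(=O)C(F)(F)F)C(F)(F)F
Why: O-silylation, bromine–lithium exchange, retro-Brook 1,3-shift of silicon from oxygen to carbon and O-triflation are the standard one-flask entry to o-silylaryl triflates, and of the two silyl triflates that can collapse to aryne C4a≡C8a this one (Si on C8a, OTf on C4a) is chosen because its phenol 6 is symmetric and shares its origin with the pendant aryl group.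

Step 6
Reactants: 11 3-[(benzyloxy)methyl]cyclobutan-1-one
Product: 13 (R)-({3-[(benzyloxy)methyl]cyclobut-1-en-1-yl}oxy)triethylsilane, via lithium enolate 12 (not isolated)
Conditions: (S,S)-bis(1-phenylethyl)amine, n-BuLi, THF, −78 to 0 °C; Et3SiCl, then 11 added slowly, −100 °C; Et3N, aq NaHCO3; Et3N-deactivated SiO2
Reagents that add atoms: chlorotriethylsilane, CC[Si](Cl)(CC)CC
Why: Enantioselective deprotonation by a chiral lithium amide with in situ silyl quench, a known desymmetrisation of 3-substituted cyclobutanones: the base selects one of the two enantiotopic α-CH2 groups and so makes prochiral C3 a stereocentre, and Et3Si rather than Me3Si lets 13 survive the chromatography that removes the secondary amine, itself an aryne trap.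

Step 7
Reactants: 10 4-(benzyloxy)-3,5-dimethoxy-2-(trimethylsilyl)phenyl trifluoromethanesulfonate; 13 (R)-({3-[(benzyloxy)methyl]cyclobut-1-en-1-yl}oxy)triethylsilane
Product: 17 (3S)-7-(benzyloxy)-3-[(benzyloxy)methyl]-6,8-dimethoxy-3,4-dihydronaphthalen-1(2H)-one, via aryne 14 (not isolated), via potassium enolate 15 (not isolated), via fused cyclobutoxide 16 (not isolated)
Conditions: KF, 18-crown-6, THF, 0 °C to rt, 13 (1.5 equiv), 10 added over 2 h; sat. aq NH4Cl
Reagents that add atoms: none
Why: Proposed new method: fluoride removes Me3Si from 10, whose triflate then leaves to give aryne 14, and Et3Si from 13 to give enolate 15; the enolate carbon C4 adds to C4a, the aryl anion left on C8a attacks the C1 carbonyl, and the central C1–C4 bond of the resulting benzo-fused bicyclo[2.2.0]hexan-1-olate 16 breaks heterolytically to the aryl ketone and a C4 benzylic anion, which is protonated on quenching. Ring B is therefore not closed by a direct six-membered cyclisation: a 4-exo-trig closure makes the benzocyclobutene ring C1–C4–C4a–C8a, and cleavage of the bond it shares with the cyclobutane merges the two four-membered rings into the six-membered one. The closest known reaction types are the acyl-alkylation of arynes by β-ketoesters and the [2+2]/fragmentation ring expansion of larger cyclic ketone enolates by arynes or cyclohexyne; a simple cyclobutanone enolate is untested, but the carbonyl of a four-membered ring is unusually electrophilic, opening of 16 releases the strain of two small rings instead of one, and the C4 anion is delocalised into the ortho acyl group, which together should make up for the missing ester. The selectivity needed is regiochemical: the C8 methoxy group, through its inductive pull, distorts 14 so that nucleophiles attack the remote and unhindered C4a and the charge builds up on C8a next to oxygen, hence C4 to C4a and C1 to C8a. No lasting stereocentre is formed, since C1 and C4 of 16 (set by approach of 14 anti to C10) end as C=O and CH2, and C3 is a spectator. Its configuration is at risk only if 15 is protonated to achiral 11 and formed again, so the medium is THF rather than acetonitrile, no neutral ketone is present, and 10 is added slowly to an excess of 13.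

Step 8
Reactants: 17 (3S)-7-(benzyloxy)-3-[(benzyloxy)methyl]-6,8-dimethoxy-3,4-dihydronaphthalen-1(2H)-one
Product: 18 methyl (3S)-7-(benzyloxy)-3-[(benzyloxy)methyl]-1-hydroxy-6,8-dimethoxy-3,4-dihydronaphthalene-2-carboxylate (β-ketoester; keto–enol mixture drawn as the enol)
Conditions: NaH, (MeO)2CO, THF, reflux; 1 M HCl, 0 °C
Reagents that add atoms: dimethyl carbonate, COC(=O)OC
Why: Claisen-type C-acylation of the ketone enolate by a carbonate, driven by formation of the stabilised β-ketoester enolate; C2 is the only enolisable position, and its configuration does not matter because it becomes sp2 in the next step.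

Step 9
Reactants: 18 methyl (3S)-7-(benzyloxy)-3-[(benzyloxy)methyl]-1-hydroxy-6,8-dimethoxy-3,4-dihydronaphthalene-2-carboxylate
Product: 19 methyl (3S)-7-(benzyloxy)-3-[(benzyloxy)methyl]-6,8-dimethoxy-1-{[(trifluoromethyl)sulfonyl]oxy}-3,4-dihydronaphthalene-2-carboxylate
Conditions: Tf2O, i-Pr2NEt, CH2Cl2, −78 °C
Reagents that add atoms: trifluoromethanesulfonic anhydride, O=S(=O)(OS(=O)(=O)C(F)(F)F)C(F)(F)F
Why: O-sulfonylation of the enol of a cyclic β-ketoester, the standard entry to β-triflyloxy acrylates; the ring allows only one alkene geometry and the weak amine base leaves C3–H alone.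

Step 10
Reactants: 19 methyl (3S)-7-(benzyloxy)-3-[(benzyloxy)methyl]-6,8-dimethoxy-1-{[(trifluoromethyl)sulfonyl]oxy}-3,4-dihydronaphthalene-2-carboxylate; 5 [4-(benzyloxy)-3,5-dimethoxyphenyl]boronic acid
Product: 20 methyl (3S)-7-(benzyloxy)-1-[4-(benzyloxy)-3,5-dimethoxyphenyl]-3-[(benzyloxy)methyl]-6,8-dimethoxy-3,4-dihydronaphthalene-2-carboxylate
Conditions: Pd(OAc)2, SPhos, K3PO4, toluene/H2O, 80 °C
Reagents that add atoms: none
Why: Suzuki–Miyaura coupling of an electron-poor enol triflate, which adds readily to zerovalent palladium; the bulky biaryl phosphine is chosen because C1 is flanked by the C8 methoxy group and the ester.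

Step 11
Reactants: 20 methyl (3S)-7-(benzyloxy)-1-[4-(benzyloxy)-3,5-dimethoxyphenyl]-3-[(benzyloxy)methyl]-6,8-dimethoxy-3,4-dihydronaphthalene-2-carboxylate
Product: 22 methyl (1R,2S,3S)-7-(benzyloxy)-1-[4-(benzyloxy)-3,5-dimethoxyphenyl]-3-[(benzyloxy)methyl]-6,8-dimethoxy-1,2,3,4-tetrahydronaphthalene-2-carboxylate, via all-cis ester 21 (not isolated)
Conditions: Mg turnings, MeOH/THF, rt, until 20 is consumed; then NaOMe, 65 °C; aq NH4Cl
Reagents that add atoms: none
Why: Dissolving-metal conjugate reduction of a β,β-diaryl acrylate followed by base epimerisation: allylic strain against the C2 ester (later its enolate) holds the C3 side chain pseudo-axial, so C1 is protonated on the opposite face and the aryl group ends cis to C10 (1R), methoxide then equilibrates the only acidic centre C2 to the ester trans to both neighbours (2S), benzyl ethers are inert, and NaOMe is withheld until 20 is gone so that its γ-acidic C3–H never meets strong base.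

Step 12
Reactants: 22 methyl (1R,2S,3S)-7-(benzyloxy)-1-[4-(benzyloxy)-3,5-dimethoxyphenyl]-3-[(benzyloxy)methyl]-6,8-dimethoxy-1,2,3,4-tetrahydronaphthalene-2-carboxylate
Product: 23 {(1R,2S,3S)-7-(benzyloxy)-1-[4-(benzyloxy)-3,5-dimethoxyphenyl]-3-[(benzyloxy)methyl]-6,8-dimethoxy-1,2,3,4-tetrahydronaphthalen-2-yl}methanol
Conditions: LiAlH4, THF, 0 °C to rt; H2O, aq NaOH work-up
Reagents that add atoms: none
Why: Hydride reduction of the ester to the primary alcohol touches no stereocentre, removes the acidity of C2–H and leaves C9–OH as the only free hydroxyl group.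

Step 13
Reactants: 23 {(1R,2S,3S)-7-(benzyloxy)-1-[4-(benzyloxy)-3,5-dimethoxyphenyl]-3-[(benzyloxy)methyl]-6,8-dimethoxy-1,2,3,4-tetrahydronaphthalen-2-yl}methanol
Product: 24 sodium {(1R,2S,3S)-7-(benzyloxy)-1-[4-(benzyloxy)-3,5-dimethoxyphenyl]-3-[(benzyloxy)methyl]-6,8-dimethoxy-1,2,3,4-tetrahydronaphthalen-2-yl}methyl sulfate
Conditions: SO3·pyridine, pyridine, rt; aq NaHCO3; SiO2 (CH2Cl2/MeOH)
Reagents that add atoms: sulfur trioxide–pyridine complex, [O-]S(=O)(=O)[n+]1ccccc1; sodium hydrogen carbonate, [Na+].OC([O-])=O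
Why: O-sulfation of a primary alcohol by an amine–SO3 complex; both phenols and C10–OH are benzylated, so only C9–O can react, and the change to the sodium salt removes pyridine, which would slow the palladium catalyst of the last step.

Step 14
Reactants: 24 sodium {(1R,2S,3S)-7-(benzyloxy)-1-[4-(benzyloxy)-3,5-dimethoxyphenyl]-3-[(benzyloxy)methyl]-6,8-dimethoxy-1,2,3,4-tetrahydronaphthalen-2-yl}methyl sulfate
Product: 26 [(1R,2S,3S)-7-hydroxy-1-(4-hydroxy-3,5-dimethoxyphenyl)-3-(hydroxymethyl)-6,8-dimethoxy-1,2,3,4-tetrahydronaphthalen-2-yl]methyl hydrogen sulfate, via sodium salt 25 (not isolated)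
Conditions: H2 (1 atm), 10% Pd/C, MeOH, rt; filter, evaporate; HCl (1.0 equiv, in EtOH), EtOH, 0 °C; filter off NaCl, evaporate cold
Reagents that add atoms: none
Why: Hydrogenolysis of two aryl benzyl ethers and one alkyl benzyl ether over palladium leaves the non-benzylic alkyl sulfate and the ring C–C bonds intact, and one equivalent of HCl in ethanol then precipitates NaCl and leaves the hydrogen sulfate.

Compound list
1 | 4-bromo-2,6-dimethoxyphenol | COc1cc(Br)cc(OC)c1O | starting material
2 | 2-(benzyloxy)-5-bromo-1,3-dimethoxybenzene | COc1cc(Br)cc(OC)c1OCc1ccccc1 | intermediate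
3 | [4-(benzyloxy)-3,5-dimethoxyphenyl]lithium | [Li]c1cc(OC)c(OCc2ccccc2)c(OC)c1 | intermediate
4 | lithium [4-(benzyloxy)-3,5-dimethoxyphenyl]tri(propan-2-yloxy)borate | [Li+].CC(C)O[B-](OC(C)C)(OC(C)C)c1cc(OC)c(OCc2ccccc2)c(OC)c1 | intermediate
5 | [4-(benzyloxy)-3,5-dimethoxyphenyl]boronic acid | OB(O)c1cc(OC)c(OCc2ccccc2)c(OC)c1 | intermediate
6 | 4-(benzyloxy)-3,5-dimethoxyphenol | COc1cc(O)cc(OC)c1OCc1ccccc1 | intermediate
7 | 4-(benzyloxy)-2-bromo-3,5-dimethoxyphenol | COc1cc(O)c(Br)c(OC)c1OCc1ccccc1 | intermediate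
8 | [4-(benzyloxy)-2-bromo-3,5-dimethoxyphenoxy]trimethylsilane | COc1cc(O[Si](C)(C)C)c(Br)c(OC)c1OCc1ccccc1 | intermediate
9 | lithium 4-(benzyloxy)-3,5-dimethoxy-2-(trimethylsilyl)phenoxide | [Li+].COc1cc([O-])c([Si](C)(C)C)c(OC)c1OCc1ccccc1 | intermediate
10 | 4-(benzyloxy)-3,5-dimethoxy-2-(trimethylsilyl)phenyl trifluoromethanesulfonate (Si on C8a, OTf on C4a) | COc1cc(OS(=O)(=O)C(F)(F)F)c([Si](C)(C)C)c(OC)c1OCc1ccccc1 | intermediate
11 | 3-[(benzyloxy)methyl]cyclobutan-1-one | O=C1CC(COCc2ccccc2)C1 | starting material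
12 | lithium (R)-3-[(benzyloxy)methyl]cyclobut-1-en-1-olate | [Li+].[O-]C1=C[C@H](COCc2ccccc2)C1 | intermediate
13 | (R)-({3-[(benzyloxy)methyl]cyclobut-1-en-1-yl}oxy)triethylsilane | CC[Si](CC)(CC)OC1=C[C@H](COCc2ccccc2)C1 | intermediate
14 | 4-(benzyloxy)-3,5-dimethoxy-1,2-didehydrobenzene (aryne C4a≡C8a) | COC1=C(OCc2ccccc2)C(OC)=CC#C1 | intermediate
15 | potassium (R)-3-[(benzyloxy)methyl]cyclobut-1-en-1-olate | [K+].[O-]C1=C[C@H](COCc2ccccc2)C1 | intermediate
16 | potassium alkoxide of the benzo-fused bicyclo[2.2.0]hexan-1-ol (C4–C4a and C1–C8a formed, C1–C4 still intact, cis ring fusion, arene anti to C10) | [K+].[O-][C@@]12C[C@@H](COCc3ccccc3)[C@@H]1c1cc(OC)c(OCc3ccccc3)c(OC)c12 | intermediate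
17 | (3S)-7-(benzyloxy)-3-[(benzyloxy)methyl]-6,8-dimethoxy-3,4-dihydronaphthalen-1(2H)-one | O=C1C[C@@H](COCc2ccccc2)Cc2cc(OC)c(OCc3ccccc3)c(OC)c21 | intermediate
18 | methyl (3S)-7-(benzyloxy)-3-[(benzyloxy)methyl]-1-hydroxy-6,8-dimethoxy-3,4-dihydronaphthalene-2-carboxylate (enol form of the β-ketoester) | COC(=O)C1=C(O)c2c(OC)c(OCc3ccccc3)c(OC)cc2C[C@@H]1COCc1ccccc1 | intermediate
19 | methyl (3S)-7-(benzyloxy)-3-[(benzyloxy)methyl]-6,8-dimethoxy-1-{[(trifluoromethyl)sulfonyl]oxy}-3,4-dihydronaphthalene-2-carboxylate | COC(=O)C1=C(OS(=O)(=O)C(F)(F)F)c2c(OC)c(OCc3ccccc3)c(OC)cc2C[C@@H]1COCc1ccccc1 | intermediate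
20 | methyl (3S)-7-(benzyloxy)-1-[4-(benzyloxy)-3,5-dimethoxyphenyl]-3-[(benzyloxy)methyl]-6,8-dimethoxy-3,4-dihydronaphthalene-2-carboxylate | COc1cc(C2=C(C(=O)OC)[C@@H](COCc3ccccc3)Cc3cc(OC)c(OCc4ccccc4)c(OC)c32)cc(OC)c1OCc1ccccc1 | intermediate
21 | methyl (1R,2R,3S)-7-(benzyloxy)-1-[4-(benzyloxy)-3,5-dimethoxyphenyl]-3-[(benzyloxy)methyl]-6,8-dimethoxy-1,2,3,4-tetrahydronaphthalene-2-carboxylate (all-cis) | COc1cc([C@@H]2c3c(cc(OC)c(OCc4ccccc4)c3OC)C[C@H](COCc3ccccc3)[C@@H]2C(=O)OC)cc(OC)c1OCc1ccccc1 | intermediate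
22 | methyl (1R,2S,3S)-7-(benzyloxy)-1-[4-(benzyloxy)-3,5-dimethoxyphenyl]-3-[(benzyloxy)methyl]-6,8-dimethoxy-1,2,3,4-tetrahydronaphthalene-2-carboxylate (all-trans) | COc1cc([C@@H]2c3c(cc(OC)c(OCc4ccccc4)c3OC)C[C@H](COCc3ccccc3)[C@H]2C(=O)OC)cc(OC)c1OCc1ccccc1 | intermediate
23 | {(1R,2S,3S)-7-(benzyloxy)-1-[4-(benzyloxy)-3,5-dimethoxyphenyl]-3-[(benzyloxy)methyl]-6,8-dimethoxy-1,2,3,4-tetrahydronaphthalen-2-yl}methanol | COc1cc([C@@H]2c3c(cc(OC)c(OCc4ccccc4)c3OC)C[C@H](COCc3ccccc3)[C@H]2CO)cc(OC)c1OCc1ccccc1 | intermediate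
24 | sodium {(1R,2S,3S)-7-(benzyloxy)-1-[4-(benzyloxy)-3,5-dimethoxyphenyl]-3-[(benzyloxy)methyl]-6,8-dimethoxy-1,2,3,4-tetrahydronaphthalen-2-yl}methyl sulfate | COc1cc([C@@H]2c3c(cc(OC)c(OCc4ccccc4)c3OC)C[C@H](COCc3ccccc3)[C@H]2COS(=O)(=O)[O-])cc(OC)c1OCc1ccccc1.[Na+] | intermediate
25 | sodium [(1R,2S,3S)-7-hydroxy-1-(4-hydroxy-3,5-dimethoxyphenyl)-3-(hydroxymethyl)-6,8-dimethoxy-1,2,3,4-tetrahydronaphthalen-2-yl]methyl sulfate | COc1cc([C@@H]2c3c(cc(OC)c(O)c3OC)C[C@H](CO)[C@H]2COS(=O)(=O)[O-])cc(OC)c1O.[Na+] | intermediate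
26 | [(1R,2S,3S)-7-hydroxy-1-(4-hydroxy-3,5-dimethoxyphenyl)-3-(hydroxymethyl)-6,8-dimethoxy-1,2,3,4-tetrahydronaphthalen-2-yl]methyl hydrogen sulfate (CNP0111670.1) | COc1cc([C@@H]2c3c(cc(OC)c(O)c3OC)C[C@H](CO)[C@H]2COS(=O)(=O)O)cc(OC)c1O | target

Total step count: 14.
Longest linear sequence: 13 steps (steps 1–5 and 7–14). Step 6 is a one-step side branch, and 5 feeds both step 3 and step 10.

Steps most likely to fail

Step 7.
- What may go wrong:
  - The C8a aryl anion may be protonated before it closes onto the carbonyl, so that only α-arylation takes place.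
  - The tetralone enolate may be arylated a second time.
  - Proton exchange at the cyclobutanone enolate may erode the enantiomeric purity.
- Fallback: it uses known chemistry, sets out from 13 and 2, comes back at 17, and makes the same two bonds one after the other.
  - Ozonolysis of 13 (O3, CH2Cl2, −78 °C; Me2S) should cleave C1=C4 to (S)-3-[(benzyloxy)methyl]-4-oxobutanoic acid F1, which is used at once because C3 is α to the aldehyde.
  - Aryllithium 3 is regenerated from 2 (n-BuLi, THF, −78 °C) and two equivalents are added to the aldehyde. This forms C4–C4a, and acidic work-up should give (4S)-5-[4-(benzyloxy)-3,5-dimethoxyphenyl]-4-[(benzyloxy)methyl]oxolan-2-one F2 as both benzylic epimers.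
  - Ionic hydrogenation (Et3SiH, BF3·OEt2, CH2Cl2, −20 to 0 °C) removes the benzylic C4–O bond and should give (S)-3-[(benzyloxy)methyl]-4-[4-(benzyloxy)-3,5-dimethoxyphenyl]butanoic acid F3.
  - Intramolecular Friedel–Crafts acylation ((CF3CO)2O, CH2Cl2, 0 °C) at either of the two equivalent ortho positions forms C1–C8a and gives 17.

Step 11.
- What may go wrong:
  - Facial selectivity in the protonation of C1 may be poor.
  - Electron transfer to the hindered, twisted tetrasubstituted acrylate may be sluggish.

Step 6.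
- What may go wrong: the base may discriminate incompletely between the enantiotopic α-protons, so that the whole series is not enantiomerically pure enough.
- Fallback: it sets out from 23 and comes back at 23, and it adds a separation of diastereomers instead of relying on the base alone.
  - Alcohol 23 is esterified with (S)-2-methoxy-2-phenylacetic acid (DCC, DMAP, CH2Cl2) to the (S)-2-methoxy-2-phenylacetate of 23 F4.
  - The (S)-2-methoxy-2-phenylacetate of the enantiomer of 23 F5, formed from the minor enantiomer, is removed by crystallisation or chromatography.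
  - Methanolysis of pure F4 (K2CO3, MeOH, rt) returns 23.

Further compounds
F1 | step 7 | (S)-3-[(benzyloxy)methyl]-4-oxobutanoic acid | O=C[C@H](COCc1ccccc1)CC(=O)O
F2 | step 7 | (4S)-5-[4-(benzyloxy)-3,5-dimethoxyphenyl]-4-[(benzyloxy)methyl]oxolan-2-one, both C5 epimers | O=C1C[C@@H](COCc2ccccc2)C(c2cc(OC)c(OCc3ccccc3)c(OC)c2)O1
F3 | step 7 | (S)-3-[(benzyloxy)methyl]-4-[4-(benzyloxy)-3,5-dimethoxyphenyl]butanoic acid | OC(=O)C[C@@H](COCc1ccccc1)Cc1cc(OC)c(OCc2ccccc2)c(OC)c1
F4 | step 6 | (S)-2-methoxy-2-phenylacetate of 23 | COc1cc([C@@H]2c3c(cc(OC)c(OCc4ccccc4)c3OC)C[C@H](COCc3ccccc3)[C@H]2COC(=O)[C@@H](OC)c2ccccc2)cc(OC)c1OCc1ccccc1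
F5 | step 6 | (S)-2-methoxy-2-phenylacetate of the enantiomer of 23 | COc1cc([C@H]2c3c(cc(OC)c(OCc4ccccc4)c3OC)C[C@@H](COCc3ccccc3)[C@@H]2COC(=O)[C@@H](OC)c2ccccc2)cc(OC)c1OCc1ccccc1
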